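**Plan**
- Retrosynthetic cuts: the O23–C1 lactone bond, C2=C3, the two C–O bonds of the 6,7-epoxide (back to a C6=C7 Z-olefin), C6=C7 itself, C17–C18 and C8–C9.
- Enabling feature: C5–OH and C8–OH lie 1,4 across C6=C7, a Z-2-ene-1,4-diol. Both oxygens fit on one silicon in a seven-membered 1,3-dioxa-2-silacyclohept-5-ene (Si, O5, C5, C6, C7, C8, O8), which can only hold a cis olefin.
- Forward order: C7–C17 bromide plus C18–C24 acetylide gives the C7–C24 allylic alcohol; an iPr2Si tether links it to the C3–C6 allylic alcohol; metathesis closes the seven-membered silaketal (C6=C7); the tether is removed; the oxirane is formed; C1–C2 are added; the 24-membered lactone closes last.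
- Stereochemistry: C23 from (R)-propylene oxide; C8/C9 from Brown (Z)-γ-alkoxyallylboration; C5 from a Sharpless kinetic resolution; C6/C7 from C8–OH-directed epoxidation; 18Z from Lindlar reduction, 6Z from the ring, 2Z from Still–Gennari olefination.

Key step: step 15

Remark: C-numbers are those of the macrolide chain (C1 lactone carbonyl to C24 methyl); 2, 9, 22 and 35 are assumed to be catalogue reagents; CIP descriptors at C6–C8 change along the route only because O-substituents change priorities (no centre is inverted once set); TBS = tert-butyldimethylsilyl, TES = triethylsilyl, PMB = 4-methoxybenzyl, MOM = methoxymethyl, Ipc = isopinocampheyl.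

**Route**

Step 1
Reactants: 1 (R)-propylene oxide; 2 (4-bromobut-1-yn-1-yl)trimethylsilane
Product: 4 (R)-7-(trimethylsilyl)hept-6-yn-2-ol, via Grignard reagent 3 (not isolated)
Conditions: Mg, THF, rt; CuI (10 mol%), 1, THF, −40 to 0 °C; NH4Cl aq.
Reagents that add atoms: none
Why: Copper-catalysed Grignard opening of a terminal epoxide at its CH2 carbon forms C21–C22 and leaves the C23 stereocentre of the epoxide untouched.

Step 2
Reactants: 4 (R)-7-(trimethylsilyl)hept-6-yn-2-ol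
Product: 5 (R)-hept-6-yn-2-ol
Conditions: K2CO3, MeOH, rt
Reagents that add atoms: none
Why: Base-mediated methanolysis of the C(sp)–Si bond (protodesilylation of an alkynylsilane) frees the terminal alkyne.

Step 3
Reactants: 5 (R)-hept-6-yn-2-ol
Product: 6 (R)-6-[(4-methoxybenzyl)oxy]hept-1-yne
Conditions: NaH, PMBCl, Bu4NI (cat.), THF/DMF, 0 °C to rt
Reagents that add atoms: 4-methoxybenzyl chloride (PMBCl), COc1ccc(CCl)cc1
Why: Williamson etherification; PMB is chosen so that C23–OH and C3–OH can later be freed in one operation.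

Step 4
Reactants: 7 9-bromononan-1-ol
Product: 8 9-bromononanal
Conditions: TEMPO (cat.), PhI(OAc)2, CH2Cl2, rt
Reagents that add atoms: none
Why: Oxoammonium (TEMPO) oxidation of a primary alcohol stops at the aldehyde and does not touch the primary bromide.

Step 5
Reactants: 8 9-bromononanal; 9 allyl methoxymethyl ether
Product: 12 (3R,4R)-12-bromo-3-(methoxymethoxy)dodec-1-en-4-ol, via allylborane 10 (not isolated), via borinate 11 (not isolated)
Conditions: 9, s-BuLi, THF, −78 °C; (−)-Ipc2BOMe; BF3·OEt2; 8, −78 °C; ethanolamine, rt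
Reagents that add atoms: none
Why: Brown (Z)-γ-alkoxyallylboration through a chair Zimmerman–Traxler transition state gives the syn C8/C9 relationship, and the Ipc groups from (+)-α-pinene direct attack to the Si face of the aldehyde, setting C9 (R) and C8 (R in this compound); the non-oxidative ethanolamine work-up keeps the alkyl bromide away from alkaline peroxide.

Step 6
Reactants: 12 (3R,4R)-12-bromo-3-(methoxymethoxy)dodec-1-en-4-ol
Product: 13 (3R,4R)-12-bromo-4-(TBSO)-3-(methoxymethoxy)dodec-1-ene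
Conditions: TBSOTf, 2,6-lutidine, CH2Cl2, −78 to 0 °C
Reagents that add atoms: tert-butyldimethylsilyl triflate (TBSOTf), CC(C)(C)[Si](C)(C)OS(=O)(=O)C(F)(F)F
Why: Silyl triflate/lutidine silylation of the hindered C9 hydroxyl is fast at low temperature, where the MOM acetal is not attacked.

Step 7
Reactants: 6 (R)-6-[(4-methoxybenzyl)oxy]hept-1-yne; 13 (3R,4R)-12-bromo-4-(TBSO)-3-(methoxymethoxy)dodec-1-ene
Product: 15 (3R,4R,18R)-4-(TBSO)-3-(methoxymethoxy)-18-(PMBO)nonadec-1-en-13-yne, via lithium acetylide 14 (not isolated)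
Conditions: 6, n-BuLi, THF, −78 °C; then 13, DMPU, −78 °C to rt
Reagents that add atoms: none
Why: SN2 alkylation of a lithium acetylide by an unbranched primary bromide in a dipolar cosolvent forms C17–C18; ethers, silyl ether and vinyl group are inert.

Step 8
Reactants: 15 (3R,4R,18R)-4-(TBSO)-3-(methoxymethoxy)-18-(PMBO)nonadec-1-en-13-yne
Product: 16 (3R,4R,13Z,18R)-4-(TBSO)-3-(methoxymethoxy)-18-(PMBO)nonadeca-1,13-diene
Conditions: H2 (1 atm), Lindlar catalyst, quinoline, EtOAc, rt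
Reagents that add atoms: none
Why: Lindlar semi-hydrogenation delivers H2 syn to the alkyne and sets the 18Z olefin; the poisoned catalyst stops at the alkene stage, as it does when vinyl groups are made from terminal alkynes, so the hindered vinyl group should survive.

Step 9
Reactants: 16 (3R,4R,13Z,18R)-4-(TBSO)-3-(methoxymethoxy)-18-(PMBO)nonadeca-1,13-diene
Product: 18 (3R,4R,13Z,18R)-4-(TBSO)-18-(PMBO)nonadeca-1,13-dien-3-ol, via bipyridinium salt 17 (not isolated)
Conditions: TMSOTf, 2,2′-bipyridyl, CH2Cl2, 0 °C to rt; then H2O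
Reagents that add atoms: none
Why: Silyl triflate/2,2′-bipyridyl cleavage of an aliphatic MOM ether converts the acetal into an N-alkoxymethyl bipyridinium salt that water hydrolyses; the medium stays near neutral, so the secondary TBS ether, the PMB ether and both olefins should be kept.

Step 10
Reactants: 19 propane-1,3-diol
Product: 20 3-[(4-methoxybenzyl)oxy]propan-1-ol
Conditions: NaH (1 equiv), PMBCl, Bu4NI (cat.), THF, 0 °C to rt (diol in excess)
Reagents that add atoms: 4-methoxybenzyl chloride (PMBCl), COc1ccc(CCl)cc1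
Why: Statistical Williamson mono-etherification of a symmetrical diol used in excess.

Step 11
Reactants: 20 3-[(4-methoxybenzyl)oxy]propan-1-ol
Product: 21 3-[(4-methoxybenzyl)oxy]propanal
Conditions: TEMPO (cat.), PhI(OAc)2, CH2Cl2, rt
Reagents that add atoms: none
Why: TEMPO oxidation under non-basic conditions gives the β-alkoxy aldehyde without β-elimination.

Step 12
Reactants: 21 3-[(4-methoxybenzyl)oxy]propanal; 22 vinylmagnesium bromide
Product: 23 rac-5-[(4-methoxybenzyl)oxy]pent-1-en-3-ol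
Conditions: THF, −78 to 0 °C; NH4Cl aq.
Reagents that add atoms: none
Why: Grignard 1,2-addition to the aldehyde gives the racemic C3–C6 allylic alcohol.

Step 13
Reactants: 23 rac-5-[(4-methoxybenzyl)oxy]pent-1-en-3-ol
Product: 24 (S)-5-[(4-methoxybenzyl)oxy]pent-1-en-3-ol
Conditions: Ti(OiPr)4 (cat.), D-(−)-DIPT, t-BuOOH (0.6 equiv), 4 Å MS, CH2Cl2, −20 °C
Reagents that add atoms: none
Why: Sharpless kinetic resolution: with D-(−)-DIPT the (R)-enantiomer is epoxidised faster (to the erythro epoxy alcohol), so the (S)-alcohol carrying the C5 configuration should be recovered when the oxidation is stopped at slightly over half conversion.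

Step 14
Reactants: 18 (3R,4R,13Z,18R)-4-(TBSO)-18-(PMBO)nonadeca-1,13-dien-3-ol; 25 dichlorodiisopropylsilane; 24 (S)-5-[(4-methoxybenzyl)oxy]pent-1-en-3-ol
Product: 27 mixed diisopropylsilaketal joining O5 of 24 to O8 of 18 (5S,8R,9R,23R), via chlorosilane 26 (not isolated)
Conditions: 25 (excess), imidazole, CH2Cl2, 0 °C; evaporate excess 25; then 24, imidazole, DMF, rt
Reagents that add atoms: none
Why: Stepwise silylation: the hindered C8 hydroxyl reacts with excess dichlorosilane to give only the monochloride, and after removal of the volatile excess the less hindered C5 alcohol displaces the second chloride, which avoids symmetrical silaketals.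

Step 15
Reactants: 27 mixed diisopropylsilaketal (5S,8R,9R,23R)
Product: 28 (4S,7R)-2,2-diisopropyl-4,7-dihydro-1,3,2-dioxasilepine carrying the C3–C4 arm at ring C4 and the C9–C24 chain at ring C7
Conditions: Grubbs II (5–10 mol%), CH2Cl2 (5 mM), 40 °C
Reagents that add atoms: none
Why: The Ru alkylidene loads on one of the two vinyl groups, the other vinyl group adds to it to give a ruthenacyclobutane, and cycloreversion expels ethylene (Chauvin cycle). The closest known reaction type is temporary silicon-tethered ring-closing metathesis of bis-allylic dialkoxysilanes to 4,7-dihydro-1,3,2-dioxasilepines. The seven-membered ring (O5–Si–O8–C8–C7=C6–C5) closes by olefin metathesis between the two terminal carbons, the new bond being the endocyclic C6=C7 double bond. No stereocentre is created; a seven-membered ring can only hold a cis double bond, so the Z geometry is structural, and C5 and C8 are untouched. The step needs chemoselectivity over the remote C18=C19 Z-olefin: closure onto it would give 12- or 16-membered rings from a disubstituted olefin, far slower than seven-ring closure between two monosubstituted olefins, and high dilution with a short reaction time should limit secondary metathesis.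

Step 16
Reactants: 28 cyclic silaketal
Product: 29 (3S,4Z,6R,7R,16Z,21R)-7-(TBSO)-1,21-bis(PMBO)docosa-4,16-diene-3,6-diol
Conditions: HF·pyridine, pyridine, THF, 0 °C
Reagents that add atoms: none
Why: Fluoride cleaves the dialkoxysilane much faster than the hindered secondary TBS ether, releasing the Z-ene-1,4-diol with both carbinol centres unchanged.

Step 17
Reactants: 29 Z-ene-1,4-diol
Product: 30 (3S,4Z,6R,7R,16Z,21R)-3,7-bis(TBSO)-1,21-bis(PMBO)docosa-4,16-dien-6-ol
Conditions: TBSCl (1.1 equiv), imidazole, CH2Cl2, 0 °C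
Reagents that add atoms: tert-butyldimethylsilyl chloride (TBSCl), CC(C)(C)[Si](C)(C)Cl
Why: Sterically controlled silylation: the C5 hydroxyl has a methylene neighbour whereas the C8 hydroxyl is flanked by the silyloxy-bearing C9, so a silyl chloride (not a triflate) should take C5–OH first.

Step 18
Reactants: 30 C5-silylated Z-allylic alcohol
Product: 31 (3S,4R,5R,6R,7R,16Z,21R)-3,7-bis(TBSO)-4,5-epoxy-1,21-bis(PMBO)docos-16-en-6-ol
Conditions: VO(acac)2 (cat.), t-BuOOH, CH2Cl2, 0 °C to rt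
Reagents that add atoms: tert-butyl hydroperoxide, CC(C)(C)OO
Why: Vanadium-catalysed hydroxyl-directed epoxidation: the C8 alkoxide binds vanadium and delivers oxygen to the face it occupies in the A(1,3)-minimised conformer (C8–H eclipsing the Z-olefin), giving the threo epoxy alcohol, which is the 6,7-cis-epoxide of the target; the isolated C18=C19 olefin has no directing group and should not react.

Step 19
Reactants: 31 epoxy alcohol
Product: 32 (3S,4R,5S,6R,7R,16Z,21R)-3,7-bis(TBSO)-4,5-epoxy-6-(TESO)-1,21-bis(PMBO)docos-16-ene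
Conditions: TESOTf, 2,6-lutidine, CH2Cl2, −78 °C
Reagents that add atoms: triethylsilyl triflate (TESOTf), CC[Si](CC)(CC)OS(=O)(=O)C(F)(F)F
Why: Low-temperature triflate silylation caps the hindered C8 hydroxyl before the epoxide can be opened, so that only C23–OH is free at the lactonisation stage.

Step 20
Reactants: 32 fully protected epoxide
Product: 33 (3S,4R,5S,6R,7R,16Z,21R)-3,7-bis(TBSO)-4,5-epoxy-6-(TESO)docos-16-ene-1,21-diol
Conditions: DDQ, CH2Cl2/pH 7 buffer, 0 °C to rt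
Reagents that add atoms: none
Why: Oxidative PMB cleavage by DDQ (hydride abstraction, then hydrolysis of the oxocarbenium ion) frees C3–OH and C23–OH together while silyl ethers, epoxide and olefin are inert.

Step 21
Reactants: 33 C3,C23-diol
Product: 34 (3S,4R,5S,6R,7R,16Z,21R)-3,7-bis(TBSO)-4,5-epoxy-21-hydroxy-6-(TESO)docos-16-enal
Conditions: TEMPO (cat.), PhI(OAc)2, CH2Cl2, rt
Reagents that add atoms: none
Why: Oxoammonium (TEMPO) oxidation is selective for the primary C3 alcohol over the secondary C23 alcohol and stops at the aldehyde.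

Step 22
Reactants: 34 hydroxy aldehyde; 35 methyl bis(2,2,2-trifluoroethyl)phosphonoacetate
Product: 37 methyl (2Z,5S,6R,7S,8R,9R,18Z,23R)-5,9-bis(TBSO)-6,7-epoxy-23-hydroxy-8-(TESO)tetracosa-2,18-dienoate, via potassium phosphonate 36 (not isolated)
Conditions: 35, KHMDS, 18-crown-6, THF, −78 °C; then 34
Reagents that add atoms: none
Why: Still–Gennari olefination: the trifluoroethyl phosphonate eliminates rapidly and irreversibly from the syn adduct under dissociating K+/18-crown-6 conditions, giving the 2Z enoate; the remote C23 hydroxyl is far less acidic than the phosphonate and is tolerated.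

Step 23
Reactants: 37 Z-enoate methyl ester
Product: 38 (2Z,5S,6R,7S,8R,9R,18Z,23R)-5,9-bis(TBSO)-6,7-epoxy-23-hydroxy-8-(TESO)tetracosa-2,18-dienoic acid
Conditions: LiOH, THF/MeOH/H2O, 0 °C to rt; dil. HCl to pH 4
Reagents that add atoms: lithium hydroxide, [Li+].[OH-]
Why: Saponification of the methyl ester by hydroxide at low temperature; the hindered silyl ethers and the epoxide are stable to these conditions.

Step 24
Reactants: 38 seco acid
Product: 40 tris-silylated 24-membered macrolactone (5-OTBS and 8-OTES and 9-OTBS), via mixed anhydride 39 (not isolated)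
Conditions: 2,4,6-Cl3C6H2COCl, Et3N, THF, rt; then DMAP, toluene (1 mM), slow addition, rt
Reagents that add atoms: none
Why: Yamaguchi macrolactonisation: DMAP attacks the less hindered enoyl carbonyl of the mixed anhydride and the unhindered C23 methyl carbinol closes the 24-membered ring under high dilution with retention at C23.

Step 25
Reactants: 40 tris-silylated macrolactone
Product: 41 AKML B
Conditions: HF·pyridine, pyridine, THF, 0 °C to rt
Reagents that add atoms: none
Why: Buffered fluoride cleavage of the three silyl ethers avoids the alkoxide conditions that could cause epoxide migration (Payne) or translactonisation onto C5–OH.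

**Compound list**

1 | (R)-propylene oxide | C[C@@H]1CO1 | starting material
2 | (4-bromobut-1-yn-1-yl)trimethylsilane | C[Si](C)(C)C#CCCBr | starting material
3 | [4-(trimethylsilyl)but-3-yn-1-yl]magnesium bromide | C[Si](C)(C)C#CCC[Mg]Br | intermediate
4 | (R)-7-(trimethylsilyl)hept-6-yn-2-ol | C[C@@H](O)CCCC#C[Si](C)(C)C | intermediate
5 | (R)-hept-6-yn-2-ol | C[C@@H](O)CCCC#C | intermediate
6 | (R)-6-[(4-methoxybenzyl)oxy]hept-1-yne | C#CCCC[C@@H](C)OCc1ccc(OC)cc1 | intermediate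
7 | 9-bromononan-1-ol | OCCCCCCCCCBr | starting material
8 | 9-bromononanal | O=CCCCCCCCCBr | intermediate
9 | allyl methoxymethyl ether [3-(methoxymethoxy)prop-1-ene] | C=CCOCOC | starting material
10 | (Z)-[3-(methoxymethoxy)prop-2-en-1-yl]bis(isopinocampheyl)borane, Ipc from (+)-α-pinene | COCO/C=C\CB([C@@H]1C[C@@H]2C[C@H]([C@H]1C)C2(C)C)[C@@H]1C[C@@H]2C[C@H]([C@H]1C)C2(C)C | intermediate
11 | (3R,4R)-12-bromo-3-(methoxymethoxy)dodec-1-en-4-yl bis(isopinocampheyl)borinate | C=C[C@@H](OCOC)[C@H](OB([C@@H]1C[C@@H]2C[C@H]([C@H]1C)C2(C)C)[C@@H]1C[C@@H]2C[C@H]([C@H]1C)C2(C)C)CCCCCCCCBr | intermediate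
12 | (3R,4R)-12-bromo-3-(methoxymethoxy)dodec-1-en-4-ol | C=C[C@@H](OCOC)[C@H](O)CCCCCCCCBr | intermediate
13 | (3R,4R)-12-bromo-4-[(tert-butyldimethylsilyl)oxy]-3-(methoxymethoxy)dodec-1-ene | C=C[C@@H](OCOC)[C@H](O[Si](C)(C)C(C)(C)C)CCCCCCCCBr | intermediate
14 | lithium acetylide of 6, lithium (R)-6-[(4-methoxybenzyl)oxy]hept-1-yn-1-ide | [Li]C#CCCC[C@@H](C)OCc1ccc(OC)cc1 | intermediate
15 | (3R,4R,18R)-4-[(tert-butyldimethylsilyl)oxy]-3-(methoxymethoxy)-18-[(4-methoxybenzyl)oxy]nonadec-1-en-13-yne | C=C[C@@H](OCOC)[C@H](O[Si](C)(C)C(C)(C)C)CCCCCCCCC#CCCC[C@@H](C)OCc1ccc(OC)cc1 | intermediate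
16 | (3R,4R,13Z,18R)-4-[(tert-butyldimethylsilyl)oxy]-3-(methoxymethoxy)-18-[(4-methoxybenzyl)oxy]nonadeca-1,13-diene | C=C[C@@H](OCOC)[C@H](O[Si](C)(C)C(C)(C)C)CCCCCCCC/C=C\CCC[C@@H](C)OCc1ccc(OC)cc1 | intermediate
17 | 1-{[(C8–O of 16)oxy]methyl}-2,2′-bipyridin-1-ium triflate (MOM methoxy replaced by N-bipyridinium; 3R,4R,13Z,18R) | C=C[C@@H](OC[n+]1ccccc1-c1ccccn1)[C@H](O[Si](C)(C)C(C)(C)C)CCCCCCCC/C=C\CCC[C@@H](C)OCc1ccc(OC)cc1.[O-]S(=O)(=O)C(F)(F)F | intermediate
18 | (3R,4R,13Z,18R)-4-[(tert-butyldimethylsilyl)oxy]-18-[(4-methoxybenzyl)oxy]nonadeca-1,13-dien-3-ol | C=C[C@@H](O)[C@H](O[Si](C)(C)C(C)(C)C)CCCCCCCC/C=C\CCC[C@@H](C)OCc1ccc(OC)cc1 | intermediate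
19 | propane-1,3-diol | OCCCO | starting material
20 | 3-[(4-methoxybenzyl)oxy]propan-1-ol | OCCCOCc1ccc(OC)cc1 | intermediate
21 | 3-[(4-methoxybenzyl)oxy]propanal | O=CCCOCc1ccc(OC)cc1 | intermediate
22 | vinylmagnesium bromide | C=C[Mg]Br | starting material
23 | rac-5-[(4-methoxybenzyl)oxy]pent-1-en-3-ol | C=CC(O)CCOCc1ccc(OC)cc1 | intermediate
24 | (S)-5-[(4-methoxybenzyl)oxy]pent-1-en-3-ol | C=C[C@@H](O)CCOCc1ccc(OC)cc1 | intermediate
25 | dichlorodiisopropylsilane | CC(C)[Si](Cl)(Cl)C(C)C | starting material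
26 | chloro(diisopropyl)silyl ether of 18 at the allylic (C8) oxygen | C=C[C@@H](O[Si](Cl)(C(C)C)C(C)C)[C@H](O[Si](C)(C)C(C)(C)C)CCCCCCCC/C=C\CCC[C@@H](C)OCc1ccc(OC)cc1 | intermediate
27 | mixed diisopropylsilaketal: iPr2Si bridging the C5 oxygen of 24 and the C8 oxygen of 18 (5S,8R,9R,18Z,23R) | C=C[C@H](CCOCc1ccc(OC)cc1)O[Si](C(C)C)(C(C)C)O[C@H](C=C)[C@H](O[Si](C)(C)C(C)(C)C)CCCCCCCC/C=C\CCC[C@@H](C)OCc1ccc(OC)cc1 | intermediate
28 | (4S,7R)-2,2-diisopropyl-4-{2-[(4-methoxybenzyl)oxy]ethyl}-7-{(1R,10Z,15R)-1-[(tert-butyldimethylsilyl)oxy]-15-[(4-methoxybenzyl)oxy]hexadec-10-en-1-yl}-4,7-dihydro-1,3,2-dioxasilepine | CC(C)[Si]1(C(C)C)O[C@@H](CCOCc2ccc(OC)cc2)/C=C\[C@H]([C@H](O[Si](C)(C)C(C)(C)C)CCCCCCCC/C=C\CCC[C@@H](C)OCc2ccc(OC)cc2)O1 | intermediate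
29 | (3S,4Z,6R,7R,16Z,21R)-7-[(tert-butyldimethylsilyl)oxy]-1,21-bis[(4-methoxybenzyl)oxy]docosa-4,16-diene-3,6-diol | COc1ccc(COCC[C@H](O)/C=C\[C@@H](O)[C@H](O[Si](C)(C)C(C)(C)C)CCCCCCCC/C=C\CCC[C@@H](C)OCc2ccc(OC)cc2)cc1 | intermediate
30 | (3S,4Z,6R,7R,16Z,21R)-3,7-bis[(tert-butyldimethylsilyl)oxy]-1,21-bis[(4-methoxybenzyl)oxy]docosa-4,16-dien-6-ol | COc1ccc(COCC[C@H](O[Si](C)(C)C(C)(C)C)/C=C\[C@@H](O)[C@H](O[Si](C)(C)C(C)(C)C)CCCCCCCC/C=C\CCC[C@@H](C)OCc2ccc(OC)cc2)cc1 | intermediate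
31 | (3S,4R,5R,6R,7R,16Z,21R)-3,7-bis[(tert-butyldimethylsilyl)oxy]-4,5-epoxy-1,21-bis[(4-methoxybenzyl)oxy]docos-16-en-6-ol (cis-epoxide) | COc1ccc(COCC[C@H](O[Si](C)(C)C(C)(C)C)[C@@H]2O[C@@H]2[C@@H](O)[C@H](O[Si](C)(C)C(C)(C)C)CCCCCCCC/C=C\CCC[C@@H](C)OCc3ccc(OC)cc3)cc1 | intermediate
32 | (3S,4R,5S,6R,7R,16Z,21R)-3,7-bis[(tert-butyldimethylsilyl)oxy]-4,5-epoxy-6-[(triethylsilyl)oxy]-1,21-bis[(4-methoxybenzyl)oxy]docos-16-ene | COc1ccc(COCC[C@H](O[Si](C)(C)C(C)(C)C)[C@@H]2O[C@@H]2[C@@H](O[Si](CC)(CC)CC)[C@H](O[Si](C)(C)C(C)(C)C)CCCCCCCC/C=C\CCC[C@@H](C)OCc3ccc(OC)cc3)cc1 | intermediate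
33 | (3S,4R,5S,6R,7R,16Z,21R)-3,7-bis[(tert-butyldimethylsilyl)oxy]-4,5-epoxy-6-[(triethylsilyl)oxy]docos-16-ene-1,21-diol | OCC[C@H](O[Si](C)(C)C(C)(C)C)[C@@H]1O[C@@H]1[C@@H](O[Si](CC)(CC)CC)[C@H](O[Si](C)(C)C(C)(C)C)CCCCCCCC/C=C\CCC[C@@H](C)O | intermediate
34 | (3S,4R,5S,6R,7R,16Z,21R)-3,7-bis[(tert-butyldimethylsilyl)oxy]-4,5-epoxy-21-hydroxy-6-[(triethylsilyl)oxy]docos-16-enal | O=CC[C@H](O[Si](C)(C)C(C)(C)C)[C@@H]1O[C@@H]1[C@@H](O[Si](CC)(CC)CC)[C@H](O[Si](C)(C)C(C)(C)C)CCCCCCCC/C=C\CCC[C@@H](C)O | intermediate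
35 | methyl bis(2,2,2-trifluoroethyl)phosphonoacetate | COC(=O)CP(=O)(OCC(F)(F)F)OCC(F)(F)F | starting material
36 | potassium salt of the carbanion of 35 | COC(=O)[CH-]P(=O)(OCC(F)(F)F)OCC(F)(F)F.[K+] | intermediate
37 | methyl (2Z,5S,6R,7S,8R,9R,18Z,23R)-5,9-bis[(tert-butyldimethylsilyl)oxy]-6,7-epoxy-23-hydroxy-8-[(triethylsilyl)oxy]tetracosa-2,18-dienoate | COC(=O)/C=C\C[C@H](O[Si](C)(C)C(C)(C)C)[C@@H]1O[C@@H]1[C@@H](O[Si](CC)(CC)CC)[C@H](O[Si](C)(C)C(C)(C)C)CCCCCCCC/C=C\CCC[C@@H](C)O | intermediate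
38 | (2Z,5S,6R,7S,8R,9R,18Z,23R)-5,9-bis[(tert-butyldimethylsilyl)oxy]-6,7-epoxy-23-hydroxy-8-[(triethylsilyl)oxy]tetracosa-2,18-dienoic acid | OC(=O)/C=C\C[C@H](O[Si](C)(C)C(C)(C)C)[C@@H]1O[C@@H]1[C@@H](O[Si](CC)(CC)CC)[C@H](O[Si](C)(C)C(C)(C)C)CCCCCCCC/C=C\CCC[C@@H](C)O | intermediate
39 | mixed anhydride of 38 with 2,4,6-trichlorobenzoic acid | O=C(OC(=O)c1c(Cl)cc(Cl)cc1Cl)/C=C\C[C@H](O[Si](C)(C)C(C)(C)C)[C@@H]1O[C@@H]1[C@@H](O[Si](CC)(CC)CC)[C@H](O[Si](C)(C)C(C)(C)C)CCCCCCCC/C=C\CCC[C@@H](C)O | intermediate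
40 | 5,9-bis-O-TBS-8-O-TES ether of AKML B (24-membered 2Z,18Z-macrolactone, 6,7-cis-epoxide; CIP 5S,6R,7S,8R,9R,23R) | C[C@@H]1CCC/C=C\CCCCCCCC[C@@H](O[Si](C)(C)C(C)(C)C)[C@H](O[Si](CC)(CC)CC)[C@H]2O[C@H]2[C@@H](O[Si](C)(C)C(C)(C)C)C/C=C\C(=O)O1 | intermediate
41 | AKML B: 24-membered (2Z,18Z)-macrolactone, 6,7-cis-epoxide, 5,8,9-triol, 23-methyl (5S,6S,7R,8S,9R,23R) | C[C@@H]1CCC/C=C\CCCCCCCC[C@@H](O)[C@H](O)[C@H]2O[C@H]2[C@@H](O)C/C=C\C(=O)O1 | target

**Step count**
Total: 25 steps. Longest linear sequence: 18 steps (7 to 41 through steps 4–9 and 14–25; equally 1 to 41 through steps 1–3, 7–9 and 14–25).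

**Steps most likely to fail**

Step 15 (ring-closing metathesis). What may go wrong: the ruthenium carbene strays to the remote C18=C19 olefin (Z/E scrambling by secondary metathesis, or closure to larger rings), or turnover stalls at the two hindered allylic silyl ethers. Fallback: join the halves before the C18=C19 olefin exists. It sets out from bromide 13. MOM cleavage as in step 9 gives, through the bipyridinium salt F1, the bromo alcohol F2. Silylation with 25 gives the chlorosilane F3 and, with 24, the bromo silaketal F4. Grubbs II then closes the cyclic silaketal F5 with no other olefin in the molecule. Alkylation of acetylide 14 with F5 (THF/DMPU; the hindered diisopropylsilylene should tolerate the acetylide) gives the enyne F6, and Lindlar reduction of F6, which leaves the ring olefin alone, comes back to the route at 28.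

Step 18 (directed epoxidation). What may go wrong: poor facial selectivity, because vanadium delivers oxygen at a small O–C–C=C dihedral and the threo preference of a Z-allylic alcohol can erode; a peracid cannot be used on 30 since it would also epoxidise C18=C19. Fallback: epoxidise in the bromide series, where the ring olefin is the only one and the more threo-selective peracid can be used. It sets out from bromide 13 and runs through F1–F5 as above. HF·pyridine frees the diol F7, TBSCl/imidazole gives the C5 silyl ether F8, and mCPBA (NaHCO3, CH2Cl2, 0 °C) gives the threo epoxy alcohol F9. TESOTf gives the silyl ether F10, alkylation of acetylide 14 gives the alkyne F11, and Lindlar reduction comes back to the route at 32.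

Step 24 (macrolactonisation). What may go wrong: Z-to-E isomerisation at C2=C3 by reversible conjugate addition of DMAP to the activated enoyl species while ring closure is slow, together with oligomerisation. Fallback: close the ring by olefination instead of acylation. It sets out from hydroxy aldehyde 34. The C23 hydroxyl is esterified (EDC, DMAP cat., CH2Cl2, 0 °C) with [bis(2,2,2-trifluoroethoxy)phosphoryl]acetic acid F12, obtained from 35 by careful saponification, to give the phosphonoacetate aldehyde F13. Intramolecular Still–Gennari olefination (KHMDS, 18-crown-6, THF, −78 °C, high dilution) forms C2=C3 and the 24-membered ring together and comes back to the route at 40.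

Further compounds
F1 | step 15 | N-alkoxymethyl-2,2′-bipyridinium triflate from bromide 13 | C=C[C@@H](OC[n+]1ccccc1-c1ccccn1)[C@H](O[Si](C)(C)C(C)(C)C)CCCCCCCCBr.[O-]S(=O)(=O)C(F)(F)F
F2 | step 15 | (3R,4R)-12-bromo-4-[(tert-butyldimethylsilyl)oxy]dodec-1-en-3-ol | C=C[C@@H](O)[C@H](O[Si](C)(C)C(C)(C)C)CCCCCCCCBr
F3 | step 15 | chloro(diisopropyl)silyl ether of F2 | C=C[C@@H](O[Si](Cl)(C(C)C)C(C)C)[C@H](O[Si](C)(C)C(C)(C)C)CCCCCCCCBr
F4 | step 15 | mixed diisopropylsilaketal of 24 and F2 | C=C[C@H](CCOCc1ccc(OC)cc1)O[Si](C(C)C)(C(C)C)O[C@H](C=C)[C@H](O[Si](C)(C)C(C)(C)C)CCCCCCCCBr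
F5 | step 15 | (4S,7R)-7-[(1R)-9-bromo-1-(TBSO)nonyl]-2,2-diisopropyl-4-[2-(PMBO)ethyl]-4,7-dihydro-1,3,2-dioxasilepine | CC(C)[Si]1(C(C)C)O[C@@H](CCOCc2ccc(OC)cc2)/C=C\[C@H]([C@H](O[Si](C)(C)C(C)(C)C)CCCCCCCCBr)O1
F6 | step 15 | C18–C19 alkyne analogue of 28 | CC(C)[Si]1(C(C)C)O[C@@H](CCOCc2ccc(OC)cc2)/C=C\[C@H]([C@H](O[Si](C)(C)C(C)(C)C)CCCCCCCCC#CCCC[C@@H](C)OCc2ccc(OC)cc2)O1
F7 | step 18 | (3S,4Z,6R,7R)-15-bromo-7-(TBSO)-1-(PMBO)pentadec-4-ene-3,6-diol | COc1ccc(COCC[C@H](O)/C=C\[C@@H](O)[C@H](O[Si](C)(C)C(C)(C)C)CCCCCCCCBr)cc1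
F8 | step 18 | (3S,4Z,6R,7R)-15-bromo-3,7-bis(TBSO)-1-(PMBO)pentadec-4-en-6-ol | COc1ccc(COCC[C@H](O[Si](C)(C)C(C)(C)C)/C=C\[C@@H](O)[C@H](O[Si](C)(C)C(C)(C)C)CCCCCCCCBr)cc1
F9 | step 18 | (3S,4R,5R,6R,7R)-15-bromo-3,7-bis(TBSO)-4,5-epoxy-1-(PMBO)pentadecan-6-ol | COc1ccc(COCC[C@H](O[Si](C)(C)C(C)(C)C)[C@@H]2O[C@@H]2[C@@H](O)[C@H](O[Si](C)(C)C(C)(C)C)CCCCCCCCBr)cc1
F10 | step 18 | (3S,4R,5S,6R,7R)-15-bromo-3,7-bis(TBSO)-4,5-epoxy-6-(TESO)-1-(PMBO)pentadecane | COc1ccc(COCC[C@H](O[Si](C)(C)C(C)(C)C)[C@@H]2O[C@@H]2[C@@H](O[Si](CC)(CC)CC)[C@H](O[Si](C)(C)C(C)(C)C)CCCCCCCCBr)cc1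
F11 | step 18 | C18–C19 alkyne analogue of 32 | COc1ccc(COCC[C@H](O[Si](C)(C)C(C)(C)C)[C@@H]2O[C@@H]2[C@@H](O[Si](CC)(CC)CC)[C@H](O[Si](C)(C)C(C)(C)C)CCCCCCCCC#CCCC[C@@H](C)OCc3ccc(OC)cc3)cc1
F12 | step 24 | [bis(2,2,2-trifluoroethoxy)phosphoryl]acetic acid | OC(=O)CP(=O)(OCC(F)(F)F)OCC(F)(F)F
F13 | step 24 | C23 [bis(2,2,2-trifluoroethoxy)phosphoryl]acetate of aldehyde 34 | O=CC[C@H](O[Si](C)(C)C(C)(C)C)[C@@H]1O[C@@H]1[C@@H](O[Si](CC)(CC)CC)[C@H](O[Si](C)(C)C(C)(C)C)CCCCCCCC/C=C\CCC[C@@H](C)OC(=O)CP(=O)(OCC(F)(F)F)OCC(F)(F)F
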